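The route rests on disconnecting the bond between the ring-fusion triamino carbon and the guanidine N–H. That carbon is first built as an aminal C–H, bonded to the pyrrole nitrogen and the lactam nitrogen, where the pyrroloimidazolone and piperidine rings meet; the neighbouring ring carbon carries an oxygen. A primary carbamate on that oxygen is turned into a rhodium nitrenoid that inserts into the aminal C–H, creating the third C–N bond, the quaternary stereocentre (with retention) and a cis-fused oxazolidinone in one operation. The precursor is a dibromopyrrole-fused tricyclic aminal carbamate with the aminal hydrogen cis to the carbamate oxygen, made from (S)-3-hydroxypiperidin-2-one by acylation, partial reduction and N-acyliminium closure.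

Key step: step 8

Remark: C-a is the ring-fusion aminal (later triamino) carbon and C-b the neighbouring oxygen-bearing ring carbon; the target is taken as the neutral guanidine, so the last step ends with neutralisation.

Step 1
Reactants: 1 (S)-3-hydroxypiperidin-2-one
Product: 2 (S)-3-[(tert-butyldimethylsilyl)oxy]piperidin-2-one
Conditions: TBSCl, imidazole, DMF, rt
Reagents that add atoms: tert-butyldimethylsilyl chloride, CC(C)(C)[Si](C)(C)Cl
Why: Silyl ether formation, in which the silylimidazolium transfers TBS to the secondary hydroxyl much faster than to the lactam N–H and no bond to the C3 stereocentre is touched.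

Step 2
Reactants: 3 4,5-dibromo-1H-pyrrole-2-carboxylic acid
Product: 4 4,5-dibromo-1H-pyrrole-2-carbonyl chloride (used crude)
Conditions: (COCl)2, cat. DMF, CH2Cl2, 0 °C → rt; evaporate
Reagents that add atoms: oxalyl chloride, ClC(=O)C(=O)Cl
Why: Acid chloride formation through the Vilsmeier-type chloroiminium species from DMF and oxalyl chloride, which the electron-poor dibromopyrrole ring tolerates.

Step 3
Reactants: 2 (S)-3-[(tert-butyldimethylsilyl)oxy]piperidin-2-one; 4 4,5-dibromo-1H-pyrrole-2-carbonyl chloride
Product: 5 (S)-3-[(tert-butyldimethylsilyl)oxy]-1-(4,5-dibromo-1H-pyrrole-2-carbonyl)piperidin-2-one (imide)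
Conditions: NaH (2.2 equiv), THF, 0 °C; then 4 in THF, slow addition, 0 °C → rt; aq. NH4Cl
Reagents that add atoms: none
Why: N-acylation of a lactam anion with an acyl chloride (imide formation), in which the second equivalent of NaH takes up the acidic pyrrole N–H so that no lactam anion is lost to it, while C3–H is not removed under these conditions and the stereocentre is kept.

Step 4
Reactants: 5 imide
Product: 6 (4,5-dibromo-1H-pyrrol-2-yl)[(3S)-3-[(tert-butyldimethylsilyl)oxy]-2-hydroxypiperidin-1-yl]methanone (N-acyl hemiaminal as a mixture at C2)
Conditions: LiEt3BH (2.2 equiv), THF, −78 °C; aq. NaHCO3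
Reagents that add atoms: none
Why: Partial reduction of an N-acyl lactam to the N-acyl hemiaminal, in which the first equivalent deprotonates the pyrrole N–H (switching off the exocyclic carbonyl by conjugation), hydride then adds to the ring carbonyl, and the tetrahedral borate persists at −78 °C so that ring opening and over-reduction are avoided; the new carbinol centre forms as a mixture that the next step erases.

Step 5
Reactants: 6 N-acyl hemiaminal
Product: 7 tricyclic aminal silyl ether (C-b S and C-a R; pyrrole N trans to OTBS; H at C-a cis to O)
Conditions: TFA (5 equiv), CH2Cl2, 0 °C → rt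
Reagents that add atoms: none
Why: N-acyliminium aminal formation, in which acid ionises the hemiaminal and the pyrrole nitrogen closes the five-membered imidazolone ring on the iminium carbon; the new aminal centre is set by the C3 silyloxy group because the pyrrole has to swing its C5–Br over C3 and should do so on the face away from the bulky OTBS, which places the pyrrole N trans to O and the aminal H cis to O.

Step 6
Reactants: 7 tricyclic aminal silyl ether
Product: 8 tricyclic aminal alcohol (C-b S and C-a R)
Conditions: HF·pyridine, THF, 0 °C → rt
Reagents that add atoms: none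
Why: Fluoride-driven desilylation (strong Si–F bond) under mildly acidic conditions that the aminal, the lactam and the C–Br bonds tolerate, with no stereocentre involved.

Step 7
Reactants: 8 tricyclic aminal alcohol; 9 trichloroacetyl isocyanate
Product: 11 tricyclic aminal carbamate (C-b S and C-a R; key-step precursor), via N-trichloroacetyl carbamate 10 (not isolated)
Conditions: Cl3CC(O)NCO, CH2Cl2, 0 °C; then K2CO3 (cat.), MeOH, rt
Reagents that add atoms: none
Why: Carbamoylation of the secondary alcohol by addition to the highly electrophilic acyl isocyanate, followed by mild methanolysis of the trichloroacetyl group on nitrogen, gives the primary carbamate without touching the C–O bond or its configuration.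

Step 8
Reactants: 11 tricyclic aminal carbamate
Product: 12 oxazolidinone-fused tetracycle (C-b S and C-a S; cis-fused)
Conditions: Rh2(OAc)4 (5 mol %), PhI(OAc)2 (1.5 equiv), MgO (2.5 equiv), CH2Cl2, 40 °C
Reagents that add atoms: none
Why: PhI(OAc)2 oxidises the carbamate NH2 to an iminoiodinane that hands its nitrene to the dirhodium carboxylate, and the electrophilic rhodium nitrenoid inserts into the aminal C–H in a concerted, asynchronous step. The closest known reaction type is the dirhodium-catalysed intramolecular C–H amination of primary carbamates to oxazolidinones, which is also known for C–H bonds next to nitrogen. The oxazolidinone closes through a five-membered (1,5) insertion transition state and can only be cis-fused to the piperidine. The new quaternary triamino stereocentre forms with retention, nitrogen taking the place of hydrogen on the face of the carbamate oxygen, so it is controlled by the carbinol centre bought with the lactam. The step must prefer the aminal C–H over the ring CH2 on the other side of C-b and over the pyrrole π system; the aminal C–H is tertiary, flanked by two nitrogens and cis to the carbamate (step 5), and the pyrrole is deactivated by two bromines and the acyl group. MgO removes the acetic acid so that the acid-sensitive aminal survives.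

Step 9
Reactants: 12 oxazolidinone-fused tetracycle
Product: 13 N-Boc oxazolidinone (geometry unchanged; C-a becomes R by priority change only)
Conditions: Boc2O, DMAP (cat.), Et3N, CH2Cl2, rt
Reagents that add atoms: di-tert-butyl dicarbonate, CC(C)(C)OC(=O)OC(=O)OC(C)(C)C
Why: N-acylation of the oxazolidinone, which carries the only N–H of the molecule, under DMAP catalysis gives the imide-type N-Boc derivative that makes the ring carbonyl cleavable, with no stereocentre touched.

Step 10
Reactants: 13 N-Boc oxazolidinone
Product: 14 Boc-amino alcohol (C-b S and C-a S)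
Conditions: Cs2CO3 (0.3 equiv), MeOH, 0 °C → rt
Reagents that add atoms: none
Why: Methanolysis of an N-Boc-activated oxazolidinone, in which methoxide attacks the ring carbonyl (the less hindered and more electrophilic carbonyl on nitrogen) and the methyl carbonate left on oxygen is transesterified, so the Boc group stays on nitrogen and both stereocentres are untouched.

Step 11
Reactants: 14 Boc-amino alcohol
Product: 15 Boc-amino ketone (C-a S)
Conditions: Dess–Martin periodinane, CH2Cl2, 0 °C → rt
Reagents that add atoms: none
Why: Dess–Martin oxidation of the secondary alcohol under near-neutral conditions, with no risk of epimerisation because the neighbouring triamino carbon bears no hydrogen.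

Step 12
Reactants: 15 Boc-amino ketone; 16 N,N′-di-Boc-N″-triflylguanidine
Product: 18 N,N′-di-Boc-guanidino ketone (C-a S), via ammonium trifluoroacetate 17 (not isolated)
Conditions: TFA, CH2Cl2, 0 °C; evaporate; then 16, Et3N, CH2Cl2, 0 °C → rt
Reagents that add atoms: none
Why: Acidolytic Boc cleavage followed by guanylation of the primary amine with the triflylguanidine, the most electrophilic common guanylating agent and therefore suited to a hindered, weakly basic amine; the ammonium salt is shielded from ionisation by the adjacent ketone and the amine is trapped as soon as Et3N frees it, with the stereocentre untouched.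

Step 13
Reactants: 18 N,N′-di-Boc-guanidino ketone
Product: 20 target CNP0143627.2 (C-b R and C-a S), via guanidinium ketone 19 (not isolated)
Conditions: TFA/CH2Cl2 (1:1), rt; then aq. NaHCO3
Reagents that add atoms: none
Why: Acidolysis of both Boc groups frees the guanidine, whose terminal nitrogen adds to the neighbouring ketone (5-exo-trig carbinolamine formation) to close the 2-aminoimidazoline; the carbinolamine centre is set by the quaternary C-a because the five-membered ring can only be cis-fused to the piperidine and the addition is reversible.

Compound list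
1 | (S)-3-hydroxypiperidin-2-one | O[C@H]1CCCNC1=O | starting material
2 | (S)-3-[(tert-butyldimethylsilyl)oxy]piperidin-2-one | CC(C)(C)[Si](C)(C)O[C@H]1CCCNC1=O | intermediate
3 | 4,5-dibromo-1H-pyrrole-2-carboxylic acid | OC(=O)c1cc(Br)c(Br)[nH]1 | starting material
4 | 4,5-dibromo-1H-pyrrole-2-carbonyl chloride | ClC(=O)c1cc(Br)c(Br)[nH]1 | intermediate
5 | (S)-3-[(tert-butyldimethylsilyl)oxy]-1-(4,5-dibromo-1H-pyrrole-2-carbonyl)piperidin-2-one | CC(C)(C)[Si](C)(C)O[C@H]1CCCN(C(=O)c2cc(Br)c(Br)[nH]2)C1=O | intermediate
6 | (4,5-dibromo-1H-pyrrol-2-yl)[(3S)-3-[(tert-butyldimethylsilyl)oxy]-2-hydroxypiperidin-1-yl]methanone, C2 epimers | CC(C)(C)[Si](C)(C)O[C@H]1CCCN(C(=O)c2cc(Br)c(Br)[nH]2)C1O | intermediate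
7 | tricyclic aminal silyl ether (C-b S, C-a R) | CC(C)(C)[Si](C)(C)O[C@H]1CCCN2C(=O)c3cc(Br)c(Br)n3[C@H]12 | intermediate
8 | tricyclic aminal alcohol (C-b S, C-a R) | O[C@H]1CCCN2C(=O)c3cc(Br)c(Br)n3[C@H]12 | intermediate
9 | trichloroacetyl isocyanate | O=C=NC(=O)C(Cl)(Cl)Cl | starting material
10 | N-trichloroacetyl carbamate of 8 | ClC(Cl)(Cl)C(=O)NC(=O)O[C@H]1CCCN2C(=O)c3cc(Br)c(Br)n3[C@H]12 | intermediate (not isolated)
11 | tricyclic aminal carbamate (C-b S, C-a R) | NC(=O)O[C@H]1CCCN2C(=O)c3cc(Br)c(Br)n3[C@H]12 | intermediate
12 | oxazolidinone-fused tetracycle (C-b S, C-a S) | O=C1O[C@H]2CCCN3C(=O)c4cc(Br)c(Br)n4[C@@]32N1 | intermediate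
13 | N-Boc oxazolidinone (C-b S, C-a R) | CC(C)(C)OC(=O)N1C(=O)O[C@H]2CCCN3C(=O)c4cc(Br)c(Br)n4[C@@]321 | intermediate
14 | Boc-amino alcohol (C-b S, C-a S) | O[C@H]1CCCN2C(=O)c3cc(Br)c(Br)n3[C@@]21NC(=O)OC(C)(C)C | intermediate
15 | Boc-amino ketone (C-a S) | O=C1CCCN2C(=O)c3cc(Br)c(Br)n3[C@@]21NC(=O)OC(C)(C)C | intermediate
16 | N,N′-di-Boc-N″-triflylguanidine | CC(C)(C)OC(=O)NC(=NS(=O)(=O)C(F)(F)F)NC(=O)OC(C)(C)C | starting material
17 | α-amino ketone as ammonium trifluoroacetate (C-a S) | O=C1CCCN2C(=O)c3cc(Br)c(Br)n3[C@@]21[NH3+].[O-]C(=O)C(F)(F)F | intermediate (not isolated)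
18 | N,N′-di-Boc-guanidino ketone (C-a S) | O=C1CCCN2C(=O)c3cc(Br)c(Br)n3[C@@]21NC(=NC(=O)OC(C)(C)C)NC(=O)OC(C)(C)C | intermediate
19 | guanidinium ketone trifluoroacetate (C-a S) | O=C1CCCN2C(=O)c3cc(Br)c(Br)n3[C@@]21NC(N)=[NH2+].[O-]C(=O)C(F)(F)F | intermediate (not isolated)
20 | CNP0143627.2 (C-b R, C-a S) | NC1=N[C@@]2(O)CCCN3C(=O)c4cc(Br)c(Br)n4[C@@]32N1 | target

Total step count: 13. Longest linear sequence: 12 steps (from 1 through steps 1 and 3 to 13; the same length from 3 through steps 2 to 13).

Steps most likely to fail

Step 8. The nitrenoid may insert into the ring CH2 on the other side of C-b, or the carbamate may be oxidised without C–N bond formation (ketone at C-b, catalyst loss to the pyrrole). The fallback replaces nitrenoid insertion by a radical relay. It is the known β C–H amination of alcohols through imidate radicals, a Hofmann–Löffler–Freytag-type 1,5-hydrogen atom transfer. It sets out from alcohol 8. Cl3CCN with catalytic DBU in CH2Cl2 should give the trichloroacetimidate F1. PhI(OAc)2 and I2 in MeCN under visible light would form the N-iodo imidate, whose nitrogen radical abstracts the aminal hydrogen (the weakest C–H, through a six-membered transition state). The carbon radical is oxidised to the N-acyliminium ion and captured by the imidate nitrogen on the face of the oxygen, giving the cis-fused 2-(trichloromethyl)oxazoline F2. Aqueous HCl in THF should open the oxazoline to the amino alcohol hydrochloride F3, and Boc2O with NaHCO3 in the same flask gives Boc-amino alcohol 14, where the route is rejoined.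

Step 12. After Boc cleavage the free amine on the triamino carbon may expel the pyrrole nitrogen (ring opening to an acylamidine) or condense with the ketone before the hindered nitrogen is guanylated. The fallback avoids both the free base and the protected guanidine. It sets out from 15, which is taken to salt 17 with TFA as before. Salt 17 is then warmed with cyanamide in aqueous ethanol buffered to pH 4–5 (50–60 °C). The amine, kept largely protonated, adds to cyanamide (the classical α-amino ketone–cyanamide condensation used for 2-aminoimidazoles) and gives the guanidinium ketone 19 directly, where the route is rejoined. Ring closure to 20 follows, and dehydration to an imidazole is impossible because C-a bears no hydrogen.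

Step 5. Facial selectivity may be poor or reversed, with the pyrrole nitrogen adding syn to the silyloxy group (the usual sense for intermolecular additions to 3-alkoxy N-acyliminium ions). That would leave the aminal hydrogen trans to oxygen and out of reach of the nitrenoid. The fallback replaces reliance on anti addition by inversion at C-b. It sets out from the antipode of 1, (R)-3-hydroxypiperidin-2-one F4, used with acid chloride 4. The operations of steps 1, 3, 4 and 5 should give the silyl ether F5, the imide F6, the hemiaminal F7 and, by syn closure, the cis tricyclic silyl ether F8, which already has the required configuration at C-a. HF·pyridine gives the cis alcohol F9. Mitsunobu inversion (4-nitrobenzoic acid, PPh3, DIAD, THF) gives the 4-nitrobenzoate F10 with inverted C-b, and K2CO3 in MeOH releases alcohol 8, where the route is rejoined.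

Further compounds
F1 | step 8 | trichloroacetimidate of alcohol 8 | ClC(Cl)(Cl)C(=N)O[C@H]1CCCN2C(=O)c3cc(Br)c(Br)n3[C@H]12
F2 | step 8 | cis-fused 2-(trichloromethyl)oxazoline | ClC(Cl)(Cl)C1O[C@H]2CCCN3C(=O)c4cc(Br)c(Br)n4[C@@]32N=1
F3 | step 8 | amino alcohol hydrochloride | O[C@H]1CCCN2C(=O)c3cc(Br)c(Br)n3[C@@]21[NH3+].[Cl-]
F0 | step 12 | none | none
F4 | step 5 | (R)-3-hydroxypiperidin-2-one | O[C@@H]1CCCNC1=O
F5 | step 5 | (R)-3-[(tert-butyldimethylsilyl)oxy]piperidin-2-one | CC(C)(C)[Si](C)(C)O[C@@H]1CCCNC1=O
F6 | step 5 | (R)-3-[(tert-butyldimethylsilyl)oxy]-1-(4,5-dibromo-1H-pyrrole-2-carbonyl)piperidin-2-one | CC(C)(C)[Si](C)(C)O[C@@H]1CCCN(C(=O)c2cc(Br)c(Br)[nH]2)C1=O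
F7 | step 5 | (3R)-N-acyl hemiaminal, C2 epimers | CC(C)(C)[Si](C)(C)O[C@@H]1CCCN(C(=O)c2cc(Br)c(Br)[nH]2)C1O
F8 | step 5 | cis tricyclic silyl ether (C-b R, C-a R) | CC(C)(C)[Si](C)(C)O[C@@H]1CCCN2C(=O)c3cc(Br)c(Br)n3[C@H]12
F9 | step 5 | cis alcohol (C-b R, C-a R) | O[C@@H]1CCCN2C(=O)c3cc(Br)c(Br)n3[C@H]12
F10 | step 5 | 4-nitrobenzoate with inverted C-b (C-b S, C-a R) | O=C(O[C@H]1CCCN2C(=O)c3cc(Br)c(Br)n3[C@H]12)c1ccc(cc1)[N+](=O)[O-]
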